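The easy step is the dissolving: with nothing consumed, the solution in the flask fills toward saturation, and by the end of the run the dissolved substrate holds a fraction a = 58.3 % of the charged solid substrate, while the coupling partner, counting self-condensation and no other loss, keeps a fraction b = 38.2 % of its own charge.

solid substrate 2.0 M; coupling partner 1.80 M; time 25 h

    2 coupling partner → self-condensation product (k1 = 3.0 × 10⁻⁴ /M/min)
    solid substrate ⇌ dissolved substrate, rate k2*(cs2 - [dissolved substrate]) while solid is left; crystals form when [dissolved substrate] > cs2 (cs2 = 1.5 M, k2 = 0.0010 /min)
    dissolved substrate + target → side product (k3 = 0.0028 /M/min)
    dissolved substrate + coupling partner ⇌ target (K4 = 0.24 /M, k4 = 0.0013 /M/min)

- percentages count the solid substrate that a species holds: one side product counts as two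
- a doubled species enters its step squared and goes two at a time
- solid, in amounts per volume of the solution: solid substrate
- at the start none of the solid substrate is in solution
- run time (flask): 25 h

- autumn: doubling the solubility in step 2, all else as stated
- summer: doubling the dissolution coefficient of step 2, all else as stated
- spring: doubling the amount of coupling partner, all else as stated

* the target standing at 25 h, as a percentage of the solid substrate charged
* the change that raises the amount of target at 25 h, in percent of the solid substrate charged most ("none" if none brings more than 2 percentage points) (autumn / summer / spring / none)
* amount of target at 25 h, in percent of the solid substrate charged, after spring

The target in the flask is treated as a quasi-steady state: the coupling step makes it, and it leaves by the way back and by the side step. Two extreme flasks can be solved in the head. Without the side step, the target stands at equilibrium, its fraction being 0.432 times a times b, here 9.61 %. With the side step far outrunning the way back, dissolved substrate cancels and the target follows the partner, at 15.9 %.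

Both exits being open, the reciprocals of the extremes add, which gives 6.00 %, lower than either extreme. The two exits are equal at a dissolved fraction of 96.7 %, the crossover fraction: the target is the equilibrium extreme divided by one plus a over this fraction, a saturation curve. Since a and b count no losses, the flask should stand below that figure.

Dissolving the whole charge is worth 2.1 percentage points on this curve, a figure that holds b fixed although each side product carries off one partner. Doubling the partner, which self-condenses at its square, is worth 1.4 points. The dissolving figure clears the bar of 2 points by 0.10 points, a margin that a loss of 0.525 % of the partner charge removes, and the side step, run through the time at a and the reckoned target, takes 32.6 % of that charge, far more, so the reckoning commits to none.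

The forecast gives 4.1 %, none, and 5.1 % after spring, holding that “doubling the partner adds only about one point because self-condensation is second order”.

The flask gives 4.14 %, best change none, and 5.22 % after spring. At 25.0 h its target was being made at 0.826 times the rate of its use. The dissolved fraction then read 44.3 % and the partner fraction 29.8 %, and with these the crossover curve gives 3.91 %.

The neighbour flask charged with 0.45 M of partner keeps the same crossover fraction, and its readings of 51.6 % and 48.1 % give 1.75 %. The computed target in that neighbour flask is 1.82 %.

(Its constants come from no measurement; the rest is arithmetic.)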